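## Retrosynthetic overview

1. Target 34 ⇐ Schenck ene reaction (singlet oxygen) on the 7E olefin of macrocyclic lactone 33; the C15 methyl ⇐ trans-selective enolate methylation of nor-lactone 31.
2. δ-Lactone ⇐ alkoxide/tert-butyl ester transesterification after ring closure; 14-membered carbocycle ⇐ intramolecular B-alkyl Suzuki coupling (C6–C7) of seco compound 26.
3. 11,12-Epoxide ⇐ Shi epoxidation; C4 vinyl carbinol ⇐ sulfonium-ylide homologation of a terminal epoxide set by Sharpless epoxidation of the C3 allylic alcohol (CBS reduction).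
4. C1 ⇐ lipase (CAL-B) desymmetrisation of prochiral glutarate 15, built from pent-4-yn-1-ol by Negishi carboalumination, Wittig, acetonitrile and malonate chemistry.
5. Ring order: 11,12-oxirane → 14-membered carbocycle → δ-lactone.

Assumption: names use cembrane numbering (C1 = ring CH carrying the C15(C17)–C16 arm, C3 = lactone O–CH, C4 = tertiary carbinol, C8 = hydroperoxide carbon, C11/C12 = epoxide); CAL-B is taken to give the S half-ester, by analogy with other 3-substituted glutarates.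

## Route

Step 1
Reactants: 1 pent-4-yn-1-ol
Product: 3 (4E)-5-bromo-4-methylpent-4-en-1-ol, via alkenylalane 2 (not isolated)
Conditions: AlMe3 (3 equiv), Cp2ZrCl2 (0.25 equiv), CH2Cl2, 0 °C → rt; then NBS, THF, −30 → 0 °C
Reagents that add atoms: trimethylaluminium C[Al](C)C; N-bromosuccinimide O=C1CCC(=O)N1Br
Why: Zirconium-catalysed Negishi carboalumination adds Me–Al syn across the terminal alkyne with methyl at the internal carbon, and bromodealumination proceeds with retention, fixing the E vinyl bromide that becomes the C7=C8 olefin.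

Step 2
Reactants: 3 (4E)-5-bromo-4-methylpent-4-en-1-ol
Product: 4 (4E)-5-bromo-4-methylpent-4-enal
Conditions: TEMPO (0.1 equiv), PhI(OAc)2 (1.1 equiv), CH2Cl2, rt
Reagents that add atoms: none
Why: Oxoammonium (TEMPO) oxidation stops at the aldehyde and leaves the vinyl bromide untouched.

Step 3
Reactants: 4 (4E)-5-bromo-4-methylpent-4-enal; 5 ethyl 2-(triphenylphosphoranylidene)propanoate
Product: 6 ethyl (2E,6E)-7-bromo-2,6-dimethylhepta-2,6-dienoate
Conditions: CH2Cl2, 40 °C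
Reagents that add atoms: none
Why: Wittig olefination with a stabilised α-methyl ylide gives the E trisubstituted enoate (typically ≥95:5), fixing the geometry of the future C11=C12 olefin.

Step 4
Reactants: 6 ethyl (2E,6E)-7-bromo-2,6-dimethylhepta-2,6-dienoate
Product: 7 (2E,6E)-7-bromo-2,6-dimethylhepta-2,6-dien-1-ol
Conditions: i-Bu2AlH (2.3 equiv), CH2Cl2, −78 °C; aq. potassium sodium tartrate
Reagents that add atoms: none
Why: Hydride 1,2-reduction of the conjugated ester gives the allylic alcohol without touching the vinyl bromide.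

Step 5
Reactants: 7 (2E,6E)-7-bromo-2,6-dimethylhepta-2,6-dien-1-ol
Product: 8 (1E,5E)-1,7-dibromo-2,6-dimethylhepta-1,5-diene
Conditions: CBr4, PPh3, CH2Cl2, 0 °C
Reagents that add atoms: tetrabromomethane BrC(Br)(Br)Br
Why: Appel bromination displaces the alkoxyphosphonium by SN2 at the primary allylic carbon without allylic transposition.

Step 6
Reactants: 8 (1E,5E)-1,7-dibromo-2,6-dimethylhepta-1,5-diene; 9 acetonitrile
Product: 10 (4E,8E)-9-bromo-4,8-dimethylnona-4,8-dienenitrile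
Conditions: n-BuLi, THF, −78 °C (9 → LiCH2CN); then 8, −78 °C
Reagents that add atoms: none
Why: SN2 alkylation of lithioacetonitrile occurs only at the allylic bromide (the vinylic bromide is inert) and adds the C14–C1 unit.

Step 7
Reactants: 10 (4E,8E)-9-bromo-4,8-dimethylnona-4,8-dienenitrile
Product: 11 (4E,8E)-9-bromo-4,8-dimethylnona-4,8-dienal
Conditions: i-Bu2AlH (1.2 equiv), CH2Cl2, −78 °C; then 1 M aq. HCl, 0 °C
Reagents that add atoms: water O
Why: Partial hydride reduction of the nitrile stops at the aluminium imine, which hydrolyses to the aldehyde.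

Step 8
Reactants: 11 (4E,8E)-9-bromo-4,8-dimethylnona-4,8-dienal; 12 dimethyl malonate (2 equivalents)
Product: 14 tetramethyl 2-[(3E,7E)-8-bromo-3,7-dimethylocta-3,7-dien-1-yl]propane-1,1,3,3-tetracarboxylate, via alkylidenemalonate 13 (not isolated)
Conditions: piperidine (0.2 equiv), AcOH (0.2 equiv), toluene, 4 Å MS, rt → 60 °C; then NaOMe (0.2 equiv), MeOH, rt
Reagents that add atoms: none
Why: Knoevenagel condensation followed by Michael addition of a second malonate gives a tetraester whose central carbon carries two identical arms, so no stereocentre is created.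

Step 9
Reactants: 14 tetramethyl 2-[(3E,7E)-8-bromo-3,7-dimethylocta-3,7-dien-1-yl]propane-1,1,3,3-tetracarboxylate
Product: 15 dimethyl 3-[(3E,7E)-8-bromo-3,7-dimethylocta-3,7-dien-1-yl]pentanedioate
Conditions: LiCl (4 equiv), H2O (4 equiv), DMSO, 150 °C
Reagents that add atoms: none
Why: Double Krapcho dealkoxycarbonylation removes one ester from each malonate unit under neutral conditions and leaves the prochiral 3-substituted glutarate.

Step 10
Reactants: 15 dimethyl 3-[(3E,7E)-8-bromo-3,7-dimethylocta-3,7-dien-1-yl]pentanedioate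
Product: 16 (3S)-3-[(3E,7E)-8-bromo-3,7-dimethylocta-3,7-dien-1-yl]-5-methoxy-5-oxopentanoic acid
Conditions: Candida antarctica lipase B (immobilised), phosphate buffer pH 7.2/acetone 9:1, 30 °C
Reagents that add atoms: water O
Why: Lipase-catalysed desymmetrisation, in which the serine hydrolase hydrolyses only one of the two enantiotopic CH2CO2Me arms, sets the first stereocentre (C1 of the target) as the S half-ester.

Step 11
Reactants: 16 (3S)-3-[(3E,7E)-8-bromo-3,7-dimethylocta-3,7-dien-1-yl]-5-methoxy-5-oxopentanoic acid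
Product: 17 1-tert-butyl 5-methyl (3R)-3-[(3E,7E)-8-bromo-3,7-dimethylocta-3,7-dien-1-yl]pentanedioate
Conditions: Cl3CC(=NH)Ot-Bu (2 equiv), CH2Cl2/cyclohexane, rt
Reagents that add atoms: tert-butyl 2,2,2-trichloroacetimidate CC(C)(C)OC(=N)C(Cl)(Cl)Cl
Why: O-alkylation of the acid by the trichloroacetimidate gives the tert-butyl ester and so differentiates the two carboxyl termini (the descriptor changes only through priorities).

Step 12
Reactants: 17 1-tert-butyl 5-methyl (3R)-3-[(3E,7E)-8-bromo-3,7-dimethylocta-3,7-dien-1-yl]pentanedioate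
Product: 18 tert-butyl (3R)-3-[(3E,7E)-8-bromo-3,7-dimethylocta-3,7-dien-1-yl]-5-[methoxy(methyl)amino]-5-oxopentanoate
Conditions: MeNH(OMe)·HCl (1.5 equiv), i-PrMgCl (3.0 equiv), THF, −20 °C
Reagents that add atoms: N,O-dimethylhydroxylamine hydrochloride CNOC.Cl
Why: Aminolysis by the magnesium amide converts the unhindered methyl ester into the Weinreb amide while the tert-butyl ester is too hindered to react.

Step 13
Reactants: 18 tert-butyl (3R)-3-[(3E,7E)-8-bromo-3,7-dimethylocta-3,7-dien-1-yl]-5-[methoxy(methyl)amino]-5-oxopentanoate; 19 isopropenylmagnesium bromide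
Product: 20 tert-butyl (3R)-3-[(3E,7E)-8-bromo-3,7-dimethylocta-3,7-dien-1-yl]-6-methyl-5-oxohept-6-enoate
Conditions: THF, −20 → 0 °C; inverse quench into cold aq. NH4Cl
Reagents that add atoms: none
Why: Weinreb ketone synthesis, in which the chelated tetrahedral intermediate survives until work-up, gives the isopropenyl ketone without over-addition or attack on the tert-butyl ester.

Step 14
Reactants: 20 tert-butyl (3R)-3-[(3E,7E)-8-bromo-3,7-dimethylocta-3,7-dien-1-yl]-6-methyl-5-oxohept-6-enoate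
Product: 21 tert-butyl (3R,5R)-3-[(3E,7E)-8-bromo-3,7-dimethylocta-3,7-dien-1-yl]-5-hydroxy-6-methylhept-6-enoate
Conditions: (S)-Me-CBS oxazaborolidine (0.2 equiv), catecholborane (1.8 equiv), toluene, −78 °C
Reagents that add atoms: none
Why: Corey–Bakshi–Shibata reduction, with the α-branched alkenyl group as the large substituent, delivers hydride to one carbonyl face under catalyst control and sets C3 of the target as R, while catecholborane does not hydroborate the alkenes at −78 °C.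

Step 15
Reactants: 21 tert-butyl (3R,5R)-3-[(3E,7E)-8-bromo-3,7-dimethylocta-3,7-dien-1-yl]-5-hydroxy-6-methylhept-6-enoate
Product: 22 tert-butyl (3R,5R)-3-[(3E,7E)-8-bromo-3,7-dimethylocta-3,7-dien-1-yl]-5-hydroxy-5-[(2S)-2-methyloxiran-2-yl]pentanoate
Conditions: Ti(OiPr)4 (0.2 equiv), D-(−)-diisopropyl tartrate (0.25 equiv), t-BuOOH (1.5 equiv), 4 Å MS, CH2Cl2, −20 °C
Reagents that add atoms: tert-butyl hydroperoxide CC(C)(C)OO
Why: Sharpless asymmetric epoxidation in its matched sense delivers oxygen syn to the hydroxyl in the conformer that avoids A(1,2) strain, giving the erythro epoxide (C4 of the target, S), while the minor C3 epimer reacts far more slowly and the isolated alkenes not at all.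

Step 16
Reactants: 22 tert-butyl (3R,5R)-3-[(3E,7E)-8-bromo-3,7-dimethylocta-3,7-dien-1-yl]-5-hydroxy-5-[(2S)-2-methyloxiran-2-yl]pentanoate
Product: 23 tert-butyl (3R,5R)-3-[(3E,7E)-8-bromo-3,7-dimethylocta-3,7-dien-1-yl]-5-[(2S)-2-methyloxiran-2-yl]-5-[(triethylsilyl)oxy]pentanoate
Conditions: Et3SiCl, imidazole, DMAP (cat.), CH2Cl2, 0 °C → rt
Reagents that add atoms: chlorotriethylsilane CC[Si](Cl)(CC)CC
Why: Silylation of the secondary alcohol prevents Payne rearrangement in the next, strongly basic step.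

Step 17
Reactants: 23 tert-butyl (3R,5R)-3-[(3E,7E)-8-bromo-3,7-dimethylocta-3,7-dien-1-yl]-5-[(2S)-2-methyloxiran-2-yl]-5-[(triethylsilyl)oxy]pentanoate
Product: 24 tert-butyl (3R,5R,6S)-3-[(3E,7E)-8-bromo-3,7-dimethylocta-3,7-dien-1-yl]-6-hydroxy-6-methyl-5-[(triethylsilyl)oxy]oct-7-enoate
Conditions: Me3S+ I− (5 equiv), n-BuLi (4.8 equiv), THF, −10 °C → rt
Reagents that add atoms: trimethylsulfonium iodide C[S+](C)C.[I-]
Why: Dimethylsulfonium methylide opens the 2,2-disubstituted oxirane at its CH2 terminus and the sulfonium alkoxide eliminates Me2S (one-carbon epoxide-to-allylic-alcohol homologation), giving the tertiary vinyl carbinol with C4 untouched.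

Step 18
Reactants: 24 tert-butyl (3R,5R,6S)-3-[(3E,7E)-8-bromo-3,7-dimethylocta-3,7-dien-1-yl]-6-hydroxy-6-methyl-5-[(triethylsilyl)oxy]oct-7-enoate
Product: 25 tert-butyl (3R,5R,6S)-3-[(3E,7E)-8-bromo-3,7-dimethylocta-3,7-dien-1-yl]-6-methyl-5-[(triethylsilyl)oxy]-6-[(trimethylsilyl)oxy]oct-7-enoate
Conditions: 1-(trimethylsilyl)imidazole, CH2Cl2, rt
Reagents that add atoms: 1-(trimethylsilyl)imidazole C[Si](C)(C)n1ccnc1
Why: Silyl transfer from a powerful, non-acidic donor caps the hindered tertiary alcohol so that it does not consume borane in step 20.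

Step 19
Reactants: 25 tert-butyl (3R,5R,6S)-3-[(3E,7E)-8-bromo-3,7-dimethylocta-3,7-dien-1-yl]-6-methyl-5-[(triethylsilyl)oxy]-6-[(trimethylsilyl)oxy]oct-7-enoate
Product: 26 tert-butyl (3R,5R,6S)-3-{2-[(2S,3S)-3-[(3E)-4-bromo-3-methylbut-3-en-1-yl]-2-methyloxiran-2-yl]ethyl}-6-methyl-5-[(triethylsilyl)oxy]-6-[(trimethylsilyl)oxy]oct-7-enoate
Conditions: ent-Shi ketone (L-fructose-derived, 0.3 equiv), Oxone (2KHSO5·KHSO4·K2SO4), K2CO3, Bu4NHSO4, MeCN–CH2(OMe)2/aq. Na2B4O7 buffer (pH 10.5), 0 °C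
Reagents that add atoms: potassium peroxymonosulfate [K+].[O-]S(=O)(=O)OO
Why: Shi asymmetric epoxidation by the chiral dioxirane epoxidises the only electron-rich trisubstituted olefin through a spiro transition state and sets C11 and C12 (S,S) under catalyst control, while the bromoalkene and the monosubstituted vinyl group are too electron-poor to react.

Step 20
Reactants: 26 tert-butyl (3R,5R,6S)-3-{2-[(2S,3S)-3-[(3E)-4-bromo-3-methylbut-3-en-1-yl]-2-methyloxiran-2-yl]ethyl}-6-methyl-5-[(triethylsilyl)oxy]-6-[(trimethylsilyl)oxy]oct-7-enoate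
Product: 28 tert-butyl 2-[(1R,3R,4S,7E,11S,12S)-11,12-epoxy-4,8,12-trimethyl-3-[(triethylsilyl)oxy]-4-[(trimethylsilyl)oxy]cyclotetradec-7-en-1-yl]acetate, via alkylborane 27 (not isolated)
Conditions: 9-BBN-H (2.5 equiv), THF, rt; H2O; then syringe-pump addition to Pd(dppf)Cl2 (0.2 equiv), AsPh3 (0.4 equiv), Cs2CO3 (3 equiv), DMF/THF/H2O, 50 °C, 1 mM
Reagents that add atoms: none
Why: 9-BBN hydroborates only the terminal vinyl group (boron at C6) and the alkylborane undergoes intramolecular B-alkyl Suzuki–Miyaura coupling with the alkenyl bromide under high dilution, closing the 14-membered ring with retention of the E geometry at C7=C8.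

Step 21
Reactants: 28 tert-butyl 2-[(1R,3R,4S,7E,11S,12S)-11,12-epoxy-4,8,12-trimethyl-3-[(triethylsilyl)oxy]-4-[(trimethylsilyl)oxy]cyclotetradec-7-en-1-yl]acetate
Product: 29 tert-butyl 2-[(1R,3R,4S,7E,11S,12S)-11,12-epoxy-3,4-dihydroxy-4,8,12-trimethylcyclotetradec-7-en-1-yl]acetate
Conditions: Bu4NF/AcOH (1:1, 4 equiv), THF, 0 °C → rt
Reagents that add atoms: none
Why: Buffered fluoride desilylation cleaves both silyl ethers without generating free alkoxide, so the epoxide and the tert-butyl ester survive.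

Step 22
Reactants: 29 tert-butyl 2-[(1R,3R,4S,7E,11S,12S)-11,12-epoxy-3,4-dihydroxy-4,8,12-trimethylcyclotetradec-7-en-1-yl]acetate
Product: 31 (1R,3R,4S,7E,11S,12S)-11,12-epoxy-4-hydroxy-17-norcembr-7-en-16,3-olide, via disodium dialkoxide 30 (not isolated)
Conditions: NaH (2.5 equiv), THF, 0 °C → rt; aq. NH4Cl
Reagents that add atoms: none
Why: Intramolecular transesterification (lactonisation) occurs because the C3 alkoxide attacks the tert-butyl ester through a six-membered transition state and expels tert-butoxide, whereas the tertiary C4 alkoxide would have to form a seven-membered ring.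

Step 23
Reactants: 31 (1R,3R,4S,7E,11S,12S)-11,12-epoxy-4-hydroxy-17-norcembr-7-en-16,3-olide
Product: 33 (1R,3R,4S,7E,11S,12S,15S)-11,12-epoxy-4-hydroxycembr-7-en-16,3-olide, via dilithium enolate 32 (not isolated)
Conditions: LiN(SiMe3)2 (2.3 equiv), THF, −78 °C; then MeI (5 equiv), −78 → −40 °C; aq. NH4Cl
Reagents that add atoms: iodomethane CI
Why: Enolate alkylation of the δ-lactone takes place on the face anti to the adjacent C1 ring substituent, giving the trans 15S methyl, which is also the thermodynamically preferred equatorial isomer.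

Step 24
Reactants: 33 (1R,3R,4S,7E,11S,12S,15S)-11,12-epoxy-4-hydroxycembr-7-en-16,3-olide
Product: 34 (1R,3R,4S,6E,8S,11S,12S,15S)-11,12-epoxy-8-hydroperoxy-4-hydroxycembr-6-en-16,3-olide
Conditions: O2, tetraphenylporphyrin (cat.), visible light, CH2Cl2, −20 °C; preparative HPLC
Reagents that add atoms: dioxygen O=O
Why: In the Schenck ene reaction singlet oxygen bonds to C8 of the only olefin and abstracts an allylic hydrogen from C6 on the more crowded side, shifting the double bond to C6=C7 (E) and creating the tertiary hydroperoxide, with C8 set by attack on the exposed face of the ring olefin and the 8S isomer separated from its C8 epimer and the 7-hydroperoxy-8(19)-ene regioisomer.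

## Compound list

1 | pent-4-yn-1-ol | C#CCCCO | starting material
2 | (E)-alkenyldimethylalane from 1 (O-aluminated) | C[Al](C)/C=C(\C)CCCO[Al](C)C | intermediate
3 | (4E)-5-bromo-4-methylpent-4-en-1-ol | OCCC/C(C)=C/Br | intermediate
4 | (4E)-5-bromo-4-methylpent-4-enal | O=CCC/C(C)=C/Br | intermediate
5 | ethyl 2-(triphenylphosphoranylidene)propanoate | CCOC(=O)C(C)=P(c1ccccc1)(c1ccccc1)c1ccccc1 | starting material
6 | ethyl (2E,6E)-7-bromo-2,6-dimethylhepta-2,6-dienoate | CCOC(=O)/C(C)=C/CC/C(C)=C/Br | intermediate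
7 | (2E,6E)-7-bromo-2,6-dimethylhepta-2,6-dien-1-ol | OC/C(C)=C/CC/C(C)=C/Br | intermediate
8 | (1E,5E)-1,7-dibromo-2,6-dimethylhepta-1,5-diene | BrC/C(C)=C/CC/C(C)=C/Br | intermediate
9 | acetonitrile | CC#N | starting material
10 | (4E,8E)-9-bromo-4,8-dimethylnona-4,8-dienenitrile | N#CCC/C(C)=C/CC/C(C)=C/Br | intermediate
11 | (4E,8E)-9-bromo-4,8-dimethylnona-4,8-dienal | O=CCC/C(C)=C/CC/C(C)=C/Br | intermediate
12 | dimethyl malonate | COC(=O)CC(=O)OC | starting material
13 | dimethyl 2-[(4E,8E)-9-bromo-4,8-dimethylnona-4,8-dien-1-ylidene]propanedioate | COC(=O)C(=CCC/C(C)=C/CC/C(C)=C/Br)C(=O)OC | intermediate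
14 | tetramethyl 2-[(3E,7E)-8-bromo-3,7-dimethylocta-3,7-dien-1-yl]propane-1,1,3,3-tetracarboxylate | COC(=O)C(C(=O)OC)C(CC/C(C)=C/CC/C(C)=C/Br)C(C(=O)OC)C(=O)OC | intermediate
15 | dimethyl 3-[(3E,7E)-8-bromo-3,7-dimethylocta-3,7-dien-1-yl]pentanedioate | COC(=O)CC(CC(=O)OC)CC/C(C)=C/CC/C(C)=C/Br | intermediate
16 | (3S)-3-[(3E,7E)-8-bromo-3,7-dimethylocta-3,7-dien-1-yl]-5-methoxy-5-oxopentanoic acid | COC(=O)C[C@H](CC(=O)O)CC/C(C)=C/CC/C(C)=C/Br | intermediate
17 | 1-tert-butyl 5-methyl (3R)-3-[(3E,7E)-8-bromo-3,7-dimethylocta-3,7-dien-1-yl]pentanedioate | COC(=O)C[C@H](CC(=O)OC(C)(C)C)CC/C(C)=C/CC/C(C)=C/Br | intermediate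
18 | tert-butyl (3R)-3-[(3E,7E)-8-bromo-3,7-dimethylocta-3,7-dien-1-yl]-5-[methoxy(methyl)amino]-5-oxopentanoate | CON(C)C(=O)C[C@H](CC(=O)OC(C)(C)C)CC/C(C)=C/CC/C(C)=C/Br | intermediate
19 | isopropenylmagnesium bromide | CC(=C)[Mg]Br | starting material
20 | tert-butyl (3R)-3-[(3E,7E)-8-bromo-3,7-dimethylocta-3,7-dien-1-yl]-6-methyl-5-oxohept-6-enoate | CC(=C)C(=O)C[C@H](CC(=O)OC(C)(C)C)CC/C(C)=C/CC/C(C)=C/Br | intermediate
21 | tert-butyl (3R,5R)-3-[(3E,7E)-8-bromo-3,7-dimethylocta-3,7-dien-1-yl]-5-hydroxy-6-methylhept-6-enoate | CC(=C)[C@H](O)C[C@H](CC(=O)OC(C)(C)C)CC/C(C)=C/CC/C(C)=C/Br | intermediate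
22 | tert-butyl (3R,5R)-3-[(3E,7E)-8-bromo-3,7-dimethylocta-3,7-dien-1-yl]-5-hydroxy-5-[(2S)-2-methyloxiran-2-yl]pentanoate | C[C@]1(CO1)[C@H](O)C[C@H](CC(=O)OC(C)(C)C)CC/C(C)=C/CC/C(C)=C/Br | intermediate
23 | tert-butyl (3R,5R)-3-[(3E,7E)-8-bromo-3,7-dimethylocta-3,7-dien-1-yl]-5-[(2S)-2-methyloxiran-2-yl]-5-[(triethylsilyl)oxy]pentanoate | C[C@]1(CO1)[C@H](O[Si](CC)(CC)CC)C[C@H](CC(=O)OC(C)(C)C)CC/C(C)=C/CC/C(C)=C/Br | intermediate
24 | tert-butyl (3R,5R,6S)-3-[(3E,7E)-8-bromo-3,7-dimethylocta-3,7-dien-1-yl]-6-hydroxy-6-methyl-5-[(triethylsilyl)oxy]oct-7-enoate | C=C[C@](C)(O)[C@H](O[Si](CC)(CC)CC)C[C@H](CC(=O)OC(C)(C)C)CC/C(C)=C/CC/C(C)=C/Br | intermediate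
25 | tert-butyl (3R,5R,6S)-3-[(3E,7E)-8-bromo-3,7-dimethylocta-3,7-dien-1-yl]-6-methyl-5-[(triethylsilyl)oxy]-6-[(trimethylsilyl)oxy]oct-7-enoate | C=C[C@](C)(O[Si](C)(C)C)[C@H](O[Si](CC)(CC)CC)C[C@H](CC(=O)OC(C)(C)C)CC/C(C)=C/CC/C(C)=C/Br | intermediate
26 | tert-butyl (3R,5R,6S)-3-{2-[(2S,3S)-3-[(3E)-4-bromo-3-methylbut-3-en-1-yl]-2-methyloxiran-2-yl]ethyl}-6-methyl-5-[(triethylsilyl)oxy]-6-[(trimethylsilyl)oxy]oct-7-enoate | C=C[C@](C)(O[Si](C)(C)C)[C@H](O[Si](CC)(CC)CC)C[C@H](CC(=O)OC(C)(C)C)CC[C@]1(C)O[C@H]1CC/C(C)=C/Br | intermediate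
27 | B-alkyl-9-borabicyclo[3.3.1]nonane from 26 (boron on the former vinyl terminus, C6) | C(C[C@](C)(O[Si](C)(C)C)[C@H](O[Si](CC)(CC)CC)C[C@H](CC(=O)OC(C)(C)C)CC[C@]1(C)O[C@H]1CC/C(C)=C/Br)B1C2CCCC1CCC2 | intermediate
28 | tert-butyl 2-[(1R,3R,4S,7E,11S,12S)-11,12-epoxy-4,8,12-trimethyl-3-[(triethylsilyl)oxy]-4-[(trimethylsilyl)oxy]cyclotetradec-7-en-1-yl]acetate | CC(C)(C)OC(=O)C[C@H]1C[C@@H](O[Si](CC)(CC)CC)[C@@](C)(O[Si](C)(C)C)CC/C=C(\C)CC[C@@H]2O[C@@]2(C)CC1 | intermediate
29 | tert-butyl 2-[(1R,3R,4S,7E,11S,12S)-11,12-epoxy-3,4-dihydroxy-4,8,12-trimethylcyclotetradec-7-en-1-yl]acetate | CC(C)(C)OC(=O)C[C@H]1C[C@@H](O)[C@@](C)(O)CC/C=C(\C)CC[C@@H]2O[C@@]2(C)CC1 | intermediate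
30 | disodium 3,4-dialkoxide of 29 | CC(C)(C)OC(=O)C[C@H]1C[C@@H]([O-])[C@@](C)([O-])CC/C=C(\C)CC[C@@H]2O[C@@]2(C)CC1.[Na+].[Na+] | intermediate
31 | (1R,3R,4S,7E,11S,12S)-11,12-epoxy-4-hydroxy-17-norcembr-7-en-16,3-olide (δ-lactone lacking the C15 methyl) | C1C(=O)O[C@@H]2C[C@H]1CC[C@]1(C)O[C@H]1CC/C(C)=C/CC[C@]2(C)O | intermediate
32 | dilithium C4-alkoxide lactone enolate of 31 | C1=C([O-])O[C@@H]2C[C@H]1CC[C@]1(C)O[C@H]1CC/C(C)=C/CC[C@]2(C)[O-].[Li+].[Li+] | intermediate
33 | (1R,3R,4S,7E,11S,12S,15S)-11,12-epoxy-4-hydroxycembr-7-en-16,3-olide | C[C@@H]1C(=O)O[C@@H]2C[C@H]1CC[C@]1(C)O[C@H]1CC/C(C)=C/CC[C@]2(C)O | intermediate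
34 | (1R,3R,4S,6E,8S,11S,12S,15S)-11,12-epoxy-8-hydroperoxy-4-hydroxycembr-6-en-16,3-olide (CNP0297487.4) | C[C@@H]1C(=O)O[C@@H]2C[C@H]1CC[C@]1(C)O[C@H]1CC[C@](C)(OO)/C=C/C[C@]2(C)O | target

## Summary

Total step count: 24. Longest linear sequence: 24 steps (from 1; compounds 5, 9, 12 and 19 are purchased).

The three steps most likely to fail, each with a fallback:

Step 10, because the sense and level of lipase selectivity on this lipophilic glutarate are not precedented for this exact substrate. The fallback replaces enzymatic hydrolysis by organocatalytic anhydride desymmetrisation. It sets out from 15: saponification (LiOH, THF/H2O) gives 3-[(3E,7E)-8-bromo-3,7-dimethylocta-3,7-dien-1-yl]pentanedioic acid F1. Ac2O at reflux closes it to 4-[(3E,7E)-8-bromo-3,7-dimethylocta-3,7-dien-1-yl]oxane-2,6-dione F2. Methanolysis of F2 at −20 °C with a cinchona-alkaloid thiourea catalyst (the quinine- or quinidine-derived pseudoenantiomer that gives the S hemiester) comes back to the route at 16.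

Step 20, because the macrocyclisation must compete with oligomerisation and protodeboronation. The fallback replaces the borane/aqueous-base ring closure by an anhydrous organozinc (Negishi) ring closure through a discrete iodide. It sets out from 26: hydroboration as before (27) with oxidative work-up (NaBO3·4H2O) gives tert-butyl (3R,5R,6S)-3-{2-[(2S,3S)-3-[(3E)-4-bromo-3-methylbut-3-en-1-yl]-2-methyloxiran-2-yl]ethyl}-8-hydroxy-6-methyl-5-[(triethylsilyl)oxy]-6-[(trimethylsilyl)oxy]octanoate F3. I2/PPh3/imidazole converts it into the corresponding 8-iodooctanoate F4. Zinc insertion (Zn dust, LiCl, THF) gives the 8-(iodozincio)octanoate F5. Slow addition of F5 to Pd2(dba)3/SPhos in THF closes the ring and comes back to the route at 28.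

Step 24, because the ene reaction gives regioisomers (7-hydroperoxy-8(19)-ene) and both C8 epimers, and the facial preference on the macrocycle cannot be predicted with confidence. The fallback is a regiospecific ionic route that delivers the peroxide to the face opposite to the one singlet oxygen uses. It sets out from 33: Markovnikov bromohydroperoxidation (1,3-dibromo-5,5-dimethylhydantoin, anhydrous H2O2 in Et2O, −40 °C) opens the bromonium ion anti at the tertiary carbon to give (1R,3R,4S,7R,8S,11S,12S,15S)-7-bromo-11,12-epoxy-8-hydroperoxy-4-hydroxycembran-16,3-olide F6. 2-Methoxypropene/PPTS masks the hydroperoxide (to prevent dioxetane closure under base) as the 8-[(2-methoxypropan-2-yl)peroxy] bromide F7. DBU (toluene, 60 °C) eliminates HBr toward C6 only, since C8 bears no hydrogen, to give (1R,3R,4S,6E,8S,11S,12S,15S)-11,12-epoxy-4-hydroxy-8-[(2-methoxypropan-2-yl)peroxy]cembr-6-en-16,3-olide F8. Aqueous AcOH/THF unmasks the hydroperoxide and comes back to the route at 34.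

## Further compounds

F1 | step 10 | 3-[(3E,7E)-8-bromo-3,7-dimethylocta-3,7-dien-1-yl]pentanedioic acid | OC(=O)CC(CC(=O)O)CC/C(C)=C/CC/C(C)=C/Br
F2 | step 10 | 4-[(3E,7E)-8-bromo-3,7-dimethylocta-3,7-dien-1-yl]oxane-2,6-dione | O=C1CC(CC/C(C)=C/CC/C(C)=C/Br)CC(=O)O1
F3 | step 20 | tert-butyl (3R,5R,6S)-3-{2-[(2S,3S)-3-[(3E)-4-bromo-3-methylbut-3-en-1-yl]-2-methyloxiran-2-yl]ethyl}-8-hydroxy-6-methyl-5-[(triethylsilyl)oxy]-6-[(trimethylsilyl)oxy]octanoate | OCC[C@](C)(O[Si](C)(C)C)[C@H](O[Si](CC)(CC)CC)C[C@H](CC(=O)OC(C)(C)C)CC[C@]1(C)O[C@H]1CC/C(C)=C/Br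
F4 | step 20 | tert-butyl (3R,5R,6S)-3-{2-[(2S,3S)-3-[(3E)-4-bromo-3-methylbut-3-en-1-yl]-2-methyloxiran-2-yl]ethyl}-8-iodo-6-methyl-5-[(triethylsilyl)oxy]-6-[(trimethylsilyl)oxy]octanoate | ICC[C@](C)(O[Si](C)(C)C)[C@H](O[Si](CC)(CC)CC)C[C@H](CC(=O)OC(C)(C)C)CC[C@]1(C)O[C@H]1CC/C(C)=C/Br
F5 | step 20 | 8-(iodozincio) analogue of F4 (alkylzinc iodide) | I[Zn]CC[C@](C)(O[Si](C)(C)C)[C@H](O[Si](CC)(CC)CC)C[C@H](CC(=O)OC(C)(C)C)CC[C@]1(C)O[C@H]1CC/C(C)=C/Br
F6 | step 24 | (1R,3R,4S,7R,8S,11S,12S,15S)-7-bromo-11,12-epoxy-8-hydroperoxy-4-hydroxycembran-16,3-olide | C[C@@H]1C(=O)O[C@@H]2C[C@H]1CC[C@]1(C)O[C@H]1CC[C@](C)(OO)[C@H](Br)CC[C@]2(C)O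
F7 | step 24 | (1R,3R,4S,7R,8S,11S,12S,15S)-7-bromo-11,12-epoxy-4-hydroxy-8-[(2-methoxypropan-2-yl)peroxy]cembran-16,3-olide | C[C@@H]1C(=O)O[C@@H]2C[C@H]1CC[C@]1(C)O[C@H]1CC[C@](C)(OOC(C)(C)OC)[C@H](Br)CC[C@]2(C)O
F8 | step 24 | (1R,3R,4S,6E,8S,11S,12S,15S)-11,12-epoxy-4-hydroxy-8-[(2-methoxypropan-2-yl)peroxy]cembr-6-en-16,3-olide | C[C@@H]1C(=O)O[C@@H]2C[C@H]1CC[C@]1(C)O[C@H]1CC[C@](C)(OOC(C)(C)OC)/C=C/C[C@]2(C)O
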